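**Plan**

1. Retrosynthesis: ring C of the flavone is cut at O1–C2 and C4–C4a (ortho-iodophenol, CO, aryl alkyne). The cyclohexane carbons are numbered C1' (CH carrying the benzylic CH2), C2' (C(OH)CH3), C3'–C5' (CH2) and C6' (C(CH3)2). The C1'–H and C2'–CH3 bonds are cut back to a 2-benzylidene-3,3-dimethylcyclohexanone, the benzylidene C=C to an aldehyde and a ring CH2, and finally the ring bonds C2'–C3' and C4'–C5' together, leaving 3,3-dimethylcyclobutanol and phenyl vinyl sulfone.
2. Enabling feature: C2', C1', C6' and C5' are contiguous, C6' is quaternary and C1' can wait as a CH2, so these four carbons can be carried as the symmetrical, strained 3,3-dimethylcyclobutanol ring. Opening its C2'–C5' bond by alkoxy-radical β-scission gives a neopentyl C5' radical (nothing to eliminate or rearrange) and a C2' carbonyl, between which the C3'–C4' ethylene unit is inserted in one radical–polar cascade.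
3. Forward order: cyclobutanol → sulfonyl-bearing cyclohexane ring → β-keto sulfone, whose sulfonyl group steers the aldol condensation with a symmetric aldehyde to C1' → enone → tertiary alcohol → saturated side chain → iodophenol → flavone ring C by carbonylative annulation → debenzylation.
4. Stereochemistry: C2' (S) from a ligand-controlled, titanium-promoted ZnMe2 addition to the enone; C1' (S) from hydroxyl-directed iridium hydrogenation (H enters cis to OH). Attachment at flavone C6 follows from the local mirror symmetry of the 2,6-bis(benzyloxy)-4-oxyphenyl unit, in which only the oxygen para to the side chain is freed to become O1.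

Key step: step 2

Remark: benzylidene compounds are drawn as E isomers; a Z component would be of no consequence, because the alkene geometry is erased in step 9.

**Route**

Step 1
Reactants: 1 3,3-dimethylcyclobutan-1-one
Product: 2 3,3-dimethylcyclobutan-1-ol
Conditions: NaBH4, MeOH, 0 °C
Reagents that add atoms: none
Why: Borohydride reduction of the strained ketone; the carbinol carbon lies on the mirror plane of the ring, so no stereocentre arises.

Step 2
Reactants: 2 3,3-dimethylcyclobutan-1-ol; 3 (ethenesulfonyl)benzene (phenyl vinyl sulfone)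
Product: 6 2-(benzenesulfonyl)-5,5-dimethylcyclohexan-1-ol, via 2,2-dimethyl-4-oxobutyl radical 4 (not isolated), via open-chain sulfonyl carbanion 5 (not isolated)
Conditions: 3 (2 equiv), CeCl3 (5 mol %), nBu4NCl (10 mol %), 9,10-diphenylanthracene (5 mol %), MeCN, 400 nm LEDs, rt, argon
Reagents that add atoms: none
Why: Proposed new method: photoinduced ligand-to-metal charge transfer in the tetravalent cerium alkoxide of 2 gives the cyclobutyloxy radical, strain-driven β-scission of either of the two equivalent ring bonds at the carbinol carbon unveils the aldehyde and the neopentyl radical 4, 4 adds to the CH2 terminus of 3 (first new bond, C4–C3 of 6), the α-sulfonyl radical is reduced by photoexcited 9,10-diphenylanthracene to carbanion 5, and 5 closes onto the aldehyde (second new bond, C2–C1 of 6), the alkoxide being protonated by fresh 2. The closest known reaction type is the cerium/anthracene dual-photocatalysed formal cycloaddition of cycloalkanols with electron-poor alkenes (alkoxy-radical β-scission, Giese addition, radical–polar crossover, intramolecular aldol closure); the extension is a vinyl sulfone as the two-carbon partner, chosen because the sulfonyl group is used again in step 6 and leaves in step 7. The cyclohexane ring closes 6-exo-trig (carbanion onto C=O) after an intermolecular first bond. The two new stereocentres (C1 and C2 of 6) are left uncontrolled on purpose: C1 is oxidised in step 3, and C2 is planarised in step 6 and loses its substituent in step 7. The step needs Giese addition to outrun reduction or hydrogen capture of 4, which the excess of 3 and the absence of any productive intramolecular path for 4 (no β-hydrogen on the quaternary carbon, closure onto the formyl group only regenerates the strained ring) should secure, and it needs carbonyl addition to outrun protonation of 5, which the aprotic medium and the six-membered transition state should secure.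

Step 3
Reactants: 6 2-(benzenesulfonyl)-5,5-dimethylcyclohexan-1-ol
Product: 7 2-(benzenesulfonyl)-5,5-dimethylcyclohexan-1-one
Conditions: Dess–Martin periodinane, CH2Cl2, 0 °C to rt
Reagents that add atoms: none
Why: Dess–Martin oxidation of the secondary alcohol to the β-keto sulfone, which removes the uncontrolled carbinol centre and makes both diastereomers of 6 converge.

Step 4
Reactants: 8 2,4,6-trihydroxybenzaldehyde
Product: 9 2,6-dihydroxy-4-(methoxymethoxy)benzaldehyde
Conditions: MOMCl (1.05 equiv), iPr2NEt (1.2 equiv), CH2Cl2, 0 °C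
Reagents that add atoms: chloromethyl methyl ether (MOMCl), COCCl
Why: Williamson-type O-alkylation; the 4-hydroxyl is the only phenol not hydrogen-bonded to the formyl group and the most acidic, so one equivalent of MOMCl should etherify it selectively.

Step 5
Reactants: 9 2,6-dihydroxy-4-(methoxymethoxy)benzaldehyde
Product: 10 2,6-bis(benzyloxy)-4-(methoxymethoxy)benzaldehyde
Conditions: BnBr (2.4 equiv), K2CO3, DMF, 60 °C
Reagents that add atoms: benzyl bromide, BrCc1ccccc1
Why: Williamson benzylation of the two chelated ortho-phenols under forcing carbonate/DMF conditions, to which the MOM acetal is inert.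

Step 6
Reactants: 7 2-(benzenesulfonyl)-5,5-dimethylcyclohexan-1-one; 10 2,6-bis(benzyloxy)-4-(methoxymethoxy)benzaldehyde
Product: 12 (2E)-6-(benzenesulfonyl)-2-{[2,6-bis(benzyloxy)-4-(methoxymethoxy)phenyl]methylidene}-3,3-dimethylcyclohexan-1-one, via aldol adduct 11 (not isolated)
Conditions: LiN(iPr)2 (2.2 equiv), THF, −78 to 0 °C; 10, −78 °C; AcOH; then PPTS (cat.), toluene, 60 °C
Reagents that add atoms: none
Why: Aldol condensation through the dianion of the β-keto sulfone: the first equivalent of base parks a stabilised anion between carbonyl and sulfonyl, so the second deprotonation and the C–C bond formation can only occur at C6 of 7 (the hindered methylene next to the gem-dimethyl carbon), and mild acid then dehydrates the electron-rich benzylic aldol 11 to the conjugated benzylidene.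

Step 7
Reactants: 12 (2E)-6-(benzenesulfonyl)-2-{[2,6-bis(benzyloxy)-4-(methoxymethoxy)phenyl]methylidene}-3,3-dimethylcyclohexan-1-one
Product: 13 (2E)-2-{[2,6-bis(benzyloxy)-4-(methoxymethoxy)phenyl]methylidene}-3,3-dimethylcyclohexan-1-one
Conditions: Al(Hg), THF/H2O, 0 °C to rt
Reagents that add atoms: none
Why: Reductive desulfonylation of a β-keto sulfone (two-electron reduction, loss of benzenesulfinate, C-protonation of the enolate), which returns the ring CH2 and erases the last uncontrolled centre.

Step 8
Reactants: 13 (2E)-2-{[2,6-bis(benzyloxy)-4-(methoxymethoxy)phenyl]methylidene}-3,3-dimethylcyclohexan-1-one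
Product: 14 (1S,2E)-2-{[2,6-bis(benzyloxy)-4-(methoxymethoxy)phenyl]methylidene}-1,3,3-trimethylcyclohexan-1-ol
Conditions: ZnMe2 (3 equiv), Ti(OiPr)4 (1.2 equiv), C2-symmetric bis(sulfonamide) diol ligand from trans-cyclohexane-1,2-diamine and 10-camphorsulfonic acid (10 mol %), toluene/hexane, rt; then H2O
Reagents that add atoms: dimethylzinc, C[Zn]C
Why: Titanium-promoted catalytic enantioselective 1,2-addition of dimethylzinc to an α-branched enone; the chiral titanium complex distinguishes the sp2 α-carbon (benzylidene, backed by the gem-dimethyl carbon) from the α'-methylene and, with the ligand enantiomer chosen for Re-face delivery, should give the (1S)-tertiary alcohol.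

Step 9
Reactants: 14 (1S,2E)-2-{[2,6-bis(benzyloxy)-4-(methoxymethoxy)phenyl]methylidene}-1,3,3-trimethylcyclohexan-1-ol
Product: 15 (1S,2S)-2-{[2,6-bis(benzyloxy)-4-(methoxymethoxy)phenyl]methyl}-1,3,3-trimethylcyclohexan-1-ol
Conditions: [Ir(cod)(PCy3)(py)]PF6 (10 mol %), H2 (1–4 atm), CH2Cl2, rt
Reagents that add atoms: none
Why: Hydroxyl-directed homogeneous hydrogenation; the cationic iridium centre binds the tertiary hydroxyl and the adjacent exocyclic alkene on one face, so hydrogen is delivered to C2 cis to OH, which sets C2 as S (arylmethyl trans to OH) whatever the alkene geometry.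

Step 10
Reactants: 15 (1S,2S)-2-{[2,6-bis(benzyloxy)-4-(methoxymethoxy)phenyl]methyl}-1,3,3-trimethylcyclohexan-1-ol
Product: 16 3,5-bis(benzyloxy)-4-{[(1S,2S)-2-hydroxy-2,6,6-trimethylcyclohexyl]methyl}phenol
Conditions: aq. HCl (cat.), MeOH/THF, rt
Reagents that add atoms: none
Why: Acid-catalysed acetal exchange to dimethoxymethane frees only the phenol para to the side chain; benzyl ethers and the unactivated tertiary alcohol should survive dilute methanolic acid, and the ortho oxygens stay blocked so that the alcohol cannot cyclise onto the ring.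

Step 11
Reactants: 16 3,5-bis(benzyloxy)-4-{[(1S,2S)-2-hydroxy-2,6,6-trimethylcyclohexyl]methyl}phenol
Product: 17 3,5-bis(benzyloxy)-4-{[(1S,2S)-2-hydroxy-2,6,6-trimethylcyclohexyl]methyl}-2-iodophenol
Conditions: N-iodosuccinimide (1.0 equiv), CH2Cl2, −20 °C
Reagents that add atoms: N-iodosuccinimide, O=C1CCC(=O)N1I
Why: Electrophilic aromatic iodination ortho to the free phenol; the para position is occupied and the two ortho positions are interchanged by rotation about the aryl–CH2 bond, so one equivalent of reagent should give a single mono-iodide.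

Step 12
Reactants: 18 3,4-bis(benzyloxy)benzaldehyde
Product: 19 1,2-bis(benzyloxy)-4-ethynylbenzene
Conditions: Ohira–Bestmann reagent, K2CO3, MeOH, rt
Reagents that add atoms: dimethyl (1-diazo-2-oxopropyl)phosphonate, COP(=O)(OC)C(=[N+]=[N-])C(C)=O
Why: Seyferth–Gilbert homologation with the Ohira–Bestmann reagent converts the aldehyde into the terminal alkyne under mild carbonate conditions.

Step 13
Reactants: 17 3,5-bis(benzyloxy)-4-{[(1S,2S)-2-hydroxy-2,6,6-trimethylcyclohexyl]methyl}-2-iodophenol; 19 1,2-bis(benzyloxy)-4-ethynylbenzene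
Product: 21 5,7-bis(benzyloxy)-2-[3,4-bis(benzyloxy)phenyl]-6-{[(1S,2S)-2-hydroxy-2,6,6-trimethylcyclohexyl]methyl}-4H-chromen-4-one, via alkynone 20 (not isolated)
Conditions: 19 (1.3 equiv), PdCl2(PPh3)2 (5 mol %), CO (1 atm), Et2NH, DMF, 60 °C
Reagents that add atoms: carbon monoxide, [C-]#[O+]
Why: Carbonylative Sonogashira coupling (oxidative addition of zerovalent palladium to the aryl iodide, CO insertion, alkynylation) gives alkynone 20, which the secondary amine turns into the flavone by conjugate addition, 6-endo closure of the phenoxide and loss of amine; because the only free phenol is the one para to the side chain, ring C can close only so as to place the side chain at C6.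

Step 14
Reactants: 21 5,7-bis(benzyloxy)-2-[3,4-bis(benzyloxy)phenyl]-6-{[(1S,2S)-2-hydroxy-2,6,6-trimethylcyclohexyl]methyl}-4H-chromen-4-one
Product: 22 2-(3,4-dihydroxyphenyl)-5,7-dihydroxy-6-{[(1S,2S)-2-hydroxy-2,6,6-trimethylcyclohexyl]methyl}-4H-chromen-4-one
Conditions: H2 (1 atm), Pd/C (10 wt %), EtOAc/MeOH, rt
Reagents that add atoms: none
Why: Hydrogenolysis of the four benzyl ethers on palladium under neutral conditions, which should spare the flavone C2=C3 bond and avoids any acid that could close the 5- or 7-hydroxyl onto the tertiary carbinol.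

**Compound list**

1 | 3,3-dimethylcyclobutan-1-one | CC1(C)CC(=O)C1 | starting material
2 | 3,3-dimethylcyclobutan-1-ol | CC1(C)CC(O)C1 | intermediate
3 | (ethenesulfonyl)benzene (phenyl vinyl sulfone) | C=CS(=O)(=O)c1ccccc1 | starting material
4 | 2,2-dimethyl-4-oxobutyl radical | [CH2]C(C)(C)CC=O | intermediate (not isolated)
5 | 1-(benzenesulfonyl)-4,4-dimethyl-6-oxohexan-1-ide | O=CCC(C)(C)CC[CH-]S(=O)(=O)c1ccccc1 | intermediate (not isolated)
6 | 2-(benzenesulfonyl)-5,5-dimethylcyclohexan-1-ol (racemic, both relative configurations) | OC1CC(C)(C)CCC1S(=O)(=O)c1ccccc1 | intermediate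
7 | 2-(benzenesulfonyl)-5,5-dimethylcyclohexan-1-one (racemic) | O=C1CC(C)(C)CCC1S(=O)(=O)c1ccccc1 | intermediate
8 | 2,4,6-trihydroxybenzaldehyde | O=Cc1c(O)cc(O)cc1O | starting material
9 | 2,6-dihydroxy-4-(methoxymethoxy)benzaldehyde | COCOc1cc(O)c(C=O)c(O)c1 | intermediate
10 | 2,6-bis(benzyloxy)-4-(methoxymethoxy)benzaldehyde | COCOc1cc(OCc2ccccc2)c(C=O)c(OCc2ccccc2)c1 | intermediate
11 | 6-(benzenesulfonyl)-2-{[2,6-bis(benzyloxy)-4-(methoxymethoxy)phenyl](hydroxy)methyl}-3,3-dimethylcyclohexan-1-one (diastereomer mixture, racemic) | O=C1C(S(=O)(=O)c2ccccc2)CCC(C)(C)C1C(O)c1c(OCc2ccccc2)cc(OCOC)cc1OCc1ccccc1 | intermediate (not isolated)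
12 | (2E)-6-(benzenesulfonyl)-2-{[2,6-bis(benzyloxy)-4-(methoxymethoxy)phenyl]methylidene}-3,3-dimethylcyclohexan-1-one (racemic) | O=C1C(S(=O)(=O)c2ccccc2)CCC(C)(C)/C1=C\c1c(OCc2ccccc2)cc(OCOC)cc1OCc1ccccc1 | intermediate
13 | (2E)-2-{[2,6-bis(benzyloxy)-4-(methoxymethoxy)phenyl]methylidene}-3,3-dimethylcyclohexan-1-one | O=C1CCCC(C)(C)/C1=C\c1c(OCc2ccccc2)cc(OCOC)cc1OCc1ccccc1 | intermediate
14 | (1S,2E)-2-{[2,6-bis(benzyloxy)-4-(methoxymethoxy)phenyl]methylidene}-1,3,3-trimethylcyclohexan-1-ol | CC1(C)CCC[C@](C)(O)/C1=C/c1c(OCc2ccccc2)cc(OCOC)cc1OCc1ccccc1 | intermediate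
15 | (1S,2S)-2-{[2,6-bis(benzyloxy)-4-(methoxymethoxy)phenyl]methyl}-1,3,3-trimethylcyclohexan-1-ol | CC1(C)CCC[C@](C)(O)[C@H]1Cc1c(OCc2ccccc2)cc(OCOC)cc1OCc1ccccc1 | intermediate
16 | 3,5-bis(benzyloxy)-4-{[(1S,2S)-2-hydroxy-2,6,6-trimethylcyclohexyl]methyl}phenol | CC1(C)CCC[C@](C)(O)[C@H]1Cc1c(OCc2ccccc2)cc(O)cc1OCc1ccccc1 | intermediate
17 | 3,5-bis(benzyloxy)-4-{[(1S,2S)-2-hydroxy-2,6,6-trimethylcyclohexyl]methyl}-2-iodophenol | CC1(C)CCC[C@](C)(O)[C@H]1Cc1c(OCc2ccccc2)cc(O)c(I)c1OCc1ccccc1 | intermediate
18 | 3,4-bis(benzyloxy)benzaldehyde | O=Cc1ccc(OCc2ccccc2)c(OCc2ccccc2)c1 | starting material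
19 | 1,2-bis(benzyloxy)-4-ethynylbenzene | C#Cc1ccc(OCc2ccccc2)c(OCc2ccccc2)c1 | intermediate
20 | 1-[2,4-bis(benzyloxy)-6-hydroxy-3-{[(1S,2S)-2-hydroxy-2,6,6-trimethylcyclohexyl]methyl}phenyl]-3-[3,4-bis(benzyloxy)phenyl]prop-2-yn-1-one | CC1(C)CCC[C@](C)(O)[C@H]1Cc1c(OCc2ccccc2)cc(O)c(C(=O)C#Cc2ccc(OCc3ccccc3)c(OCc3ccccc3)c2)c1OCc1ccccc1 | intermediate (not isolated)
21 | 5,7-bis(benzyloxy)-2-[3,4-bis(benzyloxy)phenyl]-6-{[(1S,2S)-2-hydroxy-2,6,6-trimethylcyclohexyl]methyl}-4H-chromen-4-one | CC1(C)CCC[C@](C)(O)[C@H]1Cc1c(OCc2ccccc2)cc2oc(-c3ccc(OCc4ccccc4)c(OCc4ccccc4)c3)cc(=O)c2c1OCc1ccccc1 | intermediate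
22 | 2-(3,4-dihydroxyphenyl)-5,7-dihydroxy-6-{[(1S,2S)-2-hydroxy-2,6,6-trimethylcyclohexyl]methyl}-4H-chromen-4-one | CC1(C)CCC[C@](C)(O)[C@H]1Cc1c(O)cc2oc(-c3ccc(O)c(O)c3)cc(=O)c2c1O | target

**Step count**

Total: 14 steps. Longest linear sequence: 11 steps (steps 1, 2, 3, 6, 7, 8, 9, 10, 11, 13, 14).

**Steps most likely to fail**

Step 2 (Proposed new method). The ring-opened radical may be reduced or pick up a hydrogen atom before it meets the sulfone. The carbanion may be protonated before it closes, which would stop at the open-chain sulfonyl aldehyde. The product alcohol may suffer a second β-scission and over-react. Fallback, known chemistry only, setting out from aldehyde 10 and coming back at enone 13: Me2CuLi is added to commercial 3-methylcyclohex-2-en-1-one (Et2O, −78 °C), which creates the gem-dimethyl carbon and a regiodefined enolate at the carbon between it and the carbonyl. The enolate is transmetallated with ZnCl2 and trapped with 10 to give the aldol 2-{[2,6-bis(benzyloxy)-4-(methoxymethoxy)phenyl](hydroxy)methyl}-3,3-dimethylcyclohexan-1-one F1. Mesylation and elimination (MsCl, Et3N, then DBU) give 13. The cyclohexane ring is then bought instead of built, and steps 1–3, 6 and 7 fall away.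

Step 8. Methyl transfer to the crowded conjugated carbonyl may be so slow that the uncatalysed, racemic background addition competes and the enantiomeric purity erodes; the tertiary allylic alcohol may also ionise on work-up. Fallback, setting out from 13 and coming back at 15 (it replaces step 9 as well): the exocyclic C=C of 13 is hydrogenated with a chiral cationic iridium phosphine–oxazoline catalyst, [Ir(cod)(P,N)][B(C6H3(CF3)2)4], under H2 in CH2Cl2. This sets the CH centre first (catalyst antipode chosen for 2S) and gives (2S)-2-{[2,6-bis(benzyloxy)-4-(methoxymethoxy)phenyl]methyl}-3,3-dimethylcyclohexan-1-one F2. Wittig methylenation (Ph3P=CH2, THF) gives 1,3-bis(benzyloxy)-2-{[(1S)-2,2-dimethyl-6-methylidenecyclohexyl]methyl}-5-(methoxymethoxy)benzene F3. mCPBA (CH2Cl2, NaHCO3) is expected to attack anti to the axial methyl of the gem-dimethyl carbon and give the spiro-epoxide with equatorial oxygen, (3S,4S)-4-{[2,6-bis(benzyloxy)-4-(methoxymethoxy)phenyl]methyl}-5,5-dimethyl-1-oxaspiro[2.5]octane F4. LiAlH4 (THF) opens F4 at its CH2 and gives 15.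

Step 9. The iridium catalyst may be deactivated before the crowded, aryl-shielded trisubstituted alkene is reduced. The acidic iridium hydride may ionise the tertiary allylic alcohol. Facial control is lost if the hydroxyl does not bind. Fallback, setting out from 14 and coming back at 15: silylation of the tertiary hydroxyl with (HMe2Si)2NH (60 °C) gives {[(1S,2E)-2-{[2,6-bis(benzyloxy)-4-(methoxymethoxy)phenyl]methylidene}-1,3,3-trimethylcyclohexyl]oxy}dimethylsilane F5. Pt2[(CH2=CHSiMe2)2O]3 (cat.) closes it by intramolecular hydrosilylation to the bicyclic 1-oxa-2-silacyclopentane F6; silicon goes to the benzylic carbon and hydrogen to the ring carbon from the face of the tethering oxygen, that is, cis to oxygen. nBu4NF in wet DMF then cleaves the Si–O bond and the benzylic C–Si bond (protodesilylation) to give 15.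

**Further compounds**

F1 | step 2 | 2-{[2,6-bis(benzyloxy)-4-(methoxymethoxy)phenyl](hydroxy)methyl}-3,3-dimethylcyclohexan-1-one (diastereomer mixture, racemic) | O=C1CCCC(C)(C)C1C(O)c1c(OCc2ccccc2)cc(OCOC)cc1OCc1ccccc1
F2 | step 8 | (2S)-2-{[2,6-bis(benzyloxy)-4-(methoxymethoxy)phenyl]methyl}-3,3-dimethylcyclohexan-1-one | CC1(C)CCCC(=O)[C@H]1Cc1c(OCc2ccccc2)cc(OCOC)cc1OCc1ccccc1
F3 | step 8 | 1,3-bis(benzyloxy)-2-{[(1S)-2,2-dimethyl-6-methylidenecyclohexyl]methyl}-5-(methoxymethoxy)benzene | CC1(C)CCCC(=C)[C@H]1Cc1c(OCc2ccccc2)cc(OCOC)cc1OCc1ccccc1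
F4 | step 8 | (3S,4S)-4-{[2,6-bis(benzyloxy)-4-(methoxymethoxy)phenyl]methyl}-5,5-dimethyl-1-oxaspiro[2.5]octane | CC1(C)CCC[C@@]2(CO2)[C@H]1Cc1c(OCc3ccccc3)cc(OCOC)cc1OCc1ccccc1
F5 | step 9 | {[(1S,2E)-2-{[2,6-bis(benzyloxy)-4-(methoxymethoxy)phenyl]methylidene}-1,3,3-trimethylcyclohexyl]oxy}dimethylsilane | CC1(C)CCC[C@](C)(O[SiH](C)C)/C1=C/c1c(OCc2ccccc2)cc(OCOC)cc1OCc1ccccc1
F6 | step 9 | bicyclic 1-oxa-2-silacyclopentane fused to the cyclohexane (O on the carbinol carbon, SiMe2 on the benzylic carbon, ring-fusion carbons S,S, benzylic carbon as epimer mixture) | CC1(C)CCC[C@]2(C)O[Si](C)(C)C(c3c(OCc4ccccc4)cc(OCOC)cc3OCc3ccccc3)[C@@H]12
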